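The data are simulated with made-up constants; noise was put on by code.

If your hunch holds and the isomer of the product keeps its share from Sunday's run, the flask at 1.0 M ends with target to isomer at 11.7. I doubt it. At 4.00 d the isomer reads 12.3% on Friday's run at 0.50 M, but 7.9% on Sunday's at 0.75 M.

| flask | substrate | partner | remark | time |
|---|---|---|---|---|
| Friday's | 0.50 M | 2.5 equiv | run made earlier |  |
| Sunday's | 0.75 M | 2.5 equiv | run made earlier |  |
| flask | 1.0 M | 2.50 equiv |  | 4.0 d |

| run | time / d | target / % | isomer of the product / % |
|---|---|---|---|
| Friday's | 0.333 | 74.7 | 7.6 |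
| Friday's | 0.500 | 82.4 | 8.3 |
| Friday's | 0.833 | 84.2 | 11.0 |
| Friday's | 1.67 | 86.8 | 11.1 |
| Friday's | 2.50 | 87.2 | 11.3 |
| Friday's | 4.00 | 88.1 | 12.3 |
| Sunday's | 0.250 | 79.7 | 6.2 |
| Sunday's | 0.833 | 91.4 | 7.1 |
| Sunday's | 1.25 | 92.4 | 6.7 |
| Sunday's | 2.00 | 93.7 | 7.8 |
| Sunday's | 3.00 | 92.5 | 5.4 |
| Sunday's | 4.00 | 92.7 | 7.9 |

(standard deviation of a reading: 1 percentage point)

- ratio of target to isomer of the product at 4.0 min
- ratio of target to isomer of the product at 2.5 h
- ratio of target to isomer of the product at 4.0 d

Follow one molecule of substrate. Either partner captures it and it becomes target, or it first turns into the other conformer and ends as isomer. The turn needs no partner and the capture does. At fixed equivalents I therefore expect the chance of turning to go as one over the concentration.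

So I multiply the end share of isomer by the starting concentration. Friday's run gives 0.0615 M and Sunday's 0.0592 M, a gap smaller than the scatter of one of Friday's readings multiplied the same way. I keep their mean, 0.0604 M, as the leak yield L, the isomer formed per litre by the end. In the proposed steps neither product returns, so this is kinetic control.

At 1.0 M, L gives an isomer share of 6.04%. With the rest as target, I commit to a ratio of 15.6 at 4.0 d. I expect higher ratios earlier, but give no number: Friday's ratio reads 9.83 at 0.333 d and 7.16 at 4.00 d.

The forecast says 1100 at 4.0 min, 30 at 2.5 h and 16.5 at 4.0 d, above my end value. It calls the first “very uncertain”.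

The flask gives 127, 23.1 and 18.0.

    substrate ⇌ other conformer (K = 0.380, k = 0.0230 h⁻¹)
    substrate + partner → target (k = 0.250 L mol⁻¹ h⁻¹)
    partner + other conformer → isomer of the product (k = 3.00 L mol⁻¹ h⁻¹)
    partner → decomposed reagent (k = 0.0540 h⁻¹)

In this flask the other conformer's half-life against partner at 0.458 d is 0.30 h, shorter than the 0.346 d relaxation half-life of the two conformers by their interconversion alone, both ways together. At 0.400 d the other conformer stands at 0.0318% and the isomer at 4.80%. The leak yield of this flask at 4.00 d is 0.0527 M, below my 0.0604 M. At 0.25 M of substrate with the same equivalents, the isomer reaches 20.9%, a leak yield of 0.0522 M.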